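**Strategy**

The route rests on closing ring A last at the C1–C10 bond by attack of a tertiary C10 radical on the terminal carbon of a C3 vinyl ketone. That radical is made in the same operation: a C8 acyl radical from an acyclic selenoester adds to C9 of a C9=C10 alkene and so closes ring B first. One step thus builds both rings, the quaternary C10 and C9, and leaves ketones at C3 and C8 for the 3β-acetate and the C8(17) methylene. It exploits quaternary, methyl-bearing C10 lying 1,3 to C8 in ring B and 1,4 to the C3 oxygen in ring A. The precursor is an open-chain triene with a single stereocentre, C5.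

Key step: step 8

Remark: carbon numbers in the Why lines are labdane numbers of the target; commercial methyl geranate is assumed to be the pure 2E isomer.

**Route**

Step 1
Reactants: 1 methyl geranate
Product: 3 methyl (2E)-3-methyl-6-oxohex-2-enoate, via secondary ozonide 2 (not isolated)
Conditions: O3 (1 equiv), CH2Cl2, −78 °C; then Me2S, −78 °C to rt
Reagents that add atoms: ozone (O=[O+][O-])
Why: Ozonolysis with one equivalent of ozone cleaves the electron-rich trisubstituted 6,7-alkene in preference to the ester-conjugated 2,3-alkene, and reductive work-up gives the aldehyde.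

Step 2
Reactants: 4 methyl 4-oxobutanoate
Product: 5 methyl (4Z)-5-iodohex-4-enoate
Conditions: EtPPh3I, n-BuLi, THF, 0 °C; I2, −78 °C; NaN(SiMe3)2, −20 °C; then 4, −78 °C to rt
Reagents that add atoms: ethyltriphenylphosphonium iodide (CC[P+](c1ccccc1)(c1ccccc1)c1ccccc1.[I-]); iodine (II)
Why: Wittig olefination with the α-iodoethylidene ylide (Stork–Zhao type) should give the trisubstituted vinyl iodide with iodine cis to the chain (Z), the aldehyde reacting far faster than the methyl ester.

Step 3
Reactants: 5 methyl (4Z)-5-iodohex-4-enoate; 3 methyl (2E)-3-methyl-6-oxohex-2-enoate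
Product: 6 dimethyl (2E,6R,7Z)-6-hydroxy-3,7-dimethylundeca-2,7-dienedioate
Conditions: CrCl2 (3 equiv), NiCl2 (2 mol%), chiral oxazoline–sulfonamide ligand, Et3N, THF, rt
Reagents that add atoms: none
Why: Nozaki–Hiyama–Kishi alkenylation, in which the alkenylchromium species keeps the Z geometry and adds only to the aldehyde; the ligand on chromium differentiates the aldehyde faces, and the ligand antipode that delivers the 6R carbinol (future C9) is used.

Step 4
Reactants: 6 dimethyl (2E,6R,7Z)-6-hydroxy-3,7-dimethylundeca-2,7-dienedioate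
Product: 8 dimethyl (2E,6E,8R)-3,7-dimethyl-8-(2-methyl-1-oxopropan-2-yl)undeca-2,6-dienedioate, via allyl 2-methylpropenyl ether 7 (not isolated)
Conditions: 1-iodo-2-methylprop-1-ene, CuI (10 mol%), 3,4,7,8-tetramethyl-1,10-phenanthroline (20 mol%), Cs2CO3, o-xylene, 120 °C
Reagents that add atoms: 1-iodo-2-methylprop-1-ene (CC(C)=CI)
Why: Copper-catalysed O-vinylation followed in the same flask by Claisen [3,3] rearrangement through a chair with the C1–C5 chain of the carbinol carbon equatorial should transfer the C–O chirality suprafacially to the new C–C stereocentre (8R, future C5), while forming the gem-dimethyl quaternary carbon (future C4) and the 6E alkene.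

Step 5
Reactants: 8 dimethyl (2E,6E,8R)-3,7-dimethyl-8-(2-methyl-1-oxopropan-2-yl)undeca-2,6-dienedioate
Product: 9 dimethyl (2E,6E,8R)-8-(3-hydroxy-2-methylpent-4-en-2-yl)-3,7-dimethylundeca-2,6-dienedioate (both carbinol epimers)
Conditions: vinylmagnesium bromide, THF, −78 °C; aq. NH4Cl
Reagents that add atoms: vinylmagnesium bromide (C=C[Mg]Br)
Why: Grignard 1,2-addition at −78 °C is selective for the aldehyde over both methyl esters; the new carbinol centre is not controlled and is removed by oxidation in step 7.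

Step 6
Reactants: 9 dimethyl (2E,6E,8R)-8-(3-hydroxy-2-methylpent-4-en-2-yl)-3,7-dimethylundeca-2,6-dienedioate
Product: 10 methyl (2E,6E,8R)-8-(3-hydroxy-2-methylpent-4-en-2-yl)-3,7-dimethyl-11-oxo-11-(phenylselanyl)undeca-2,6-dienoate
Conditions: Me2AlSePh (from AlMe3 and PhSeH, 2.5 equiv), CH2Cl2, 0 °C to rt
Reagents that add atoms: dimethylaluminium phenylselenolate (C[Al](C)[Se]c1ccccc1)
Why: Aluminium selenolate transacylation should convert the unhindered saturated methyl ester into the Se-phenyl selenoester, while the conjugated, β,β-disubstituted enoate ester reacts much more slowly and the hindered alcohol is only masked as its aluminium alkoxide.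

Step 7
Reactants: 10 methyl (2E,6E,8R)-8-(3-hydroxy-2-methylpent-4-en-2-yl)-3,7-dimethyl-11-oxo-11-(phenylselanyl)undeca-2,6-dienoate
Product: 11 methyl (2E,6E,8R)-3,7-dimethyl-8-(2-methyl-3-oxopent-4-en-2-yl)-11-oxo-11-(phenylselanyl)undeca-2,6-dienoate
Conditions: Dess–Martin periodinane, NaHCO3, CH2Cl2, 0 °C
Reagents that add atoms: none
Why: Dess–Martin oxidation of the secondary allylic alcohol gives the vinyl ketone under buffered, non-nucleophilic conditions that should leave the selenoester and the new enone intact.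

Step 8
Reactants: 11 methyl (2E,6E,8R)-3,7-dimethyl-8-(2-methyl-3-oxopent-4-en-2-yl)-11-oxo-11-(phenylselanyl)undeca-2,6-dienoate
Product: 12 methyl (13E)-3,8-dioxo-17-norlabd-13-en-15-oate (trans-decalin; 5α-H, 9α-H, 10β-CH3)
Conditions: Bu3SnH (1.3 equiv, syringe pump), AIBN (cat.), benzene, 80 °C, 2 mM; then DBU (cat.), CH2Cl2, rt
Reagents that add atoms: none
Why: The stannyl radical abstracts PhSe to give the C8 acyl radical, which adds 6-endo-trig to C9 of the C9=C10 alkene (5-exo attack at the fully substituted C10 is disfavoured) and so closes ring B; the resulting tertiary, nucleophilic C10 radical then adds 6-endo-trig to the terminal C1 of the C3 vinyl ketone, forming the C1–C10 bond and ring A, and the C2 α-keto radical takes hydrogen from Bu3SnH. The closest known reaction type is the acyl radical (selenoester) polyene cyclisation with consecutive 6-endo closures, ended here by a Giese-type addition to an enone. C9 is set in the chair-like first transition state (C5 substituent and C11 chain both equatorial, E alkene) and, being α to the C8 ketone, is converged by DBU to the equatorial side chain. C10 is set by C5: the tether on the equatorial C4 substituent should reach the planar C10 radical through the chair–chair (trans-decalin) transition state, which places the methyl axial. The step needs 6-endo over 5-exo closure twice and cyclisation faster than hydrogen transfer; the substitution at C10, the polarity match between the tertiary radical and the enone, and slow addition of Bu3SnH at high dilution secure this.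

Step 9
Reactants: 12 methyl (13E)-3,8-dioxo-17-norlabd-13-en-15-oate
Product: 13 methyl (13E)-3β-hydroxy-8-oxo-17-norlabd-13-en-15-oate
Conditions: NaBH4 (0.3 equiv), MeOH/CH2Cl2, −78 °C
Reagents that add atoms: none
Why: Hydride should add axially from the α face of the C3 ketone, as is general for 4,4-dimethyl-3-ketones, to give the equatorial 3β-alcohol, while the C8 ketone is spared because its axial face is blocked by the syn-axial C10 methyl and its equatorial face by the C9 side chain.

Step 10
Reactants: 13 methyl (13E)-3β-hydroxy-8-oxo-17-norlabd-13-en-15-oate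
Product: 14 methyl (13E)-3β-hydroxylabda-8(17),13-dien-15-oate
Conditions: Zn, CH2Br2, TiCl4, THF/CH2Cl2, 0 °C to rt
Reagents that add atoms: dibromomethane (BrCBr)
Why: Takai–Lombardo methylenation is non-basic, so the hindered, enolisable C8 ketone should give the 8(17)-methylene without epimerisation at C9 and without touching the enoate or the free hydroxyl.

Step 11
Reactants: 14 methyl (13E)-3β-hydroxylabda-8(17),13-dien-15-oate
Product: 15 (13E)-3β-hydroxylabda-8(17),13-dien-15-oic acid
Conditions: LiOH, THF/MeOH/H2O, 50 °C; then 1 M HCl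
Reagents that add atoms: lithium hydroxide ([Li+].[OH-])
Why: Saponification of the methyl enoate; no other group is base-labile, and the conjugated 13E isomer is the thermodynamic one.

Step 12
Reactants: 15 (13E)-3β-hydroxylabda-8(17),13-dien-15-oic acid
Product: 17 (13E)-3β-acetoxylabda-8(17),13-dien-15-oic acid, via mixed acetic anhydride 16 (not isolated)
Conditions: Ac2O, pyridine, DMAP (cat.), CH2Cl2, rt; then H2O/THF
Reagents that add atoms: acetic anhydride (CC(=O)OC(C)=O); water (O)
Why: DMAP-catalysed acylation of the equatorial 3β-hydroxyl; the carboxyl group is acetylated only to a mixed anhydride, which water cleaves back to the acid on work-up.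

**Compound list**

1 | methyl geranate, methyl (2E)-3,7-dimethylocta-2,6-dienoate | COC(=O)/C=C(\C)CCC=C(C)C | starting material
2 | secondary ozonide, methyl (2E)-5-(5,5-dimethyl-1,2,4-trioxolan-3-yl)-3-methylpent-2-enoate | COC(=O)/C=C(\C)CCC1OOC(C)(C)O1 | intermediate
3 | methyl (2E)-3-methyl-6-oxohex-2-enoate | COC(=O)/C=C(\C)CCC=O | intermediate
4 | methyl 4-oxobutanoate | COC(=O)CCC=O | starting material
5 | methyl (4Z)-5-iodohex-4-enoate | COC(=O)CC/C=C(\I)C | intermediate
6 | dimethyl (2E,6R,7Z)-6-hydroxy-3,7-dimethylundeca-2,7-dienedioate | COC(=O)/C=C(\C)CC[C@@H](O)/C(C)=C\CCC(=O)OC | intermediate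
7 | dimethyl (2E,6R,7Z)-3,7-dimethyl-6-[(2-methylprop-1-en-1-yl)oxy]undeca-2,7-dienedioate | COC(=O)/C=C(\C)CC[C@@H](OC=C(C)C)/C(C)=C\CCC(=O)OC | intermediate
8 | dimethyl (2E,6E,8R)-3,7-dimethyl-8-(2-methyl-1-oxopropan-2-yl)undeca-2,6-dienedioate | COC(=O)CC[C@H](/C(C)=C/CC/C(C)=C/C(=O)OC)C(C)(C)C=O | intermediate
9 | dimethyl (2E,6E,8R)-8-(3-hydroxy-2-methylpent-4-en-2-yl)-3,7-dimethylundeca-2,6-dienedioate (carbinol epimers) | COC(=O)CC[C@H](/C(C)=C/CC/C(C)=C/C(=O)OC)C(C)(C)C(O)C=C | intermediate
10 | methyl (2E,6E,8R)-8-(3-hydroxy-2-methylpent-4-en-2-yl)-3,7-dimethyl-11-oxo-11-(phenylselanyl)undeca-2,6-dienoate | O=C([Se]c1ccccc1)CC[C@H](/C(C)=C/CC/C(C)=C/C(=O)OC)C(C)(C)C(O)C=C | intermediate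
11 | methyl (2E,6E,8R)-3,7-dimethyl-8-(2-methyl-3-oxopent-4-en-2-yl)-11-oxo-11-(phenylselanyl)undeca-2,6-dienoate | O=C([Se]c1ccccc1)CC[C@H](/C(C)=C/CC/C(C)=C/C(=O)OC)C(C)(C)C(=O)C=C | intermediate
12 | methyl (13E)-3,8-dioxo-17-norlabd-13-en-15-oate | O=C1CC[C@H]2C(C)(C)C(=O)CC[C@]2(C)[C@H]1CC/C(C)=C/C(=O)OC | intermediate
13 | methyl (13E)-3β-hydroxy-8-oxo-17-norlabd-13-en-15-oate | O=C1CC[C@H]2C(C)(C)[C@@H](O)CC[C@]2(C)[C@H]1CC/C(C)=C/C(=O)OC | intermediate
14 | methyl (13E)-3β-hydroxylabda-8(17),13-dien-15-oate | C=C1CC[C@H]2C(C)(C)[C@@H](O)CC[C@]2(C)[C@H]1CC/C(C)=C/C(=O)OC | intermediate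
15 | (13E)-3β-hydroxylabda-8(17),13-dien-15-oic acid | C=C1CC[C@H]2C(C)(C)[C@@H](O)CC[C@]2(C)[C@H]1CC/C(C)=C/C(=O)O | intermediate
16 | acetic (13E)-3β-acetoxylabda-8(17),13-dien-15-oic anhydride | C=C1CC[C@H]2C(C)(C)[C@@H](OC(C)=O)CC[C@]2(C)[C@H]1CC/C(C)=C/C(=O)OC(C)=O | intermediate
17 | (13E)-3β-acetoxylabda-8(17),13-dien-15-oic acid | C=C1CC[C@H]2C(C)(C)[C@@H](OC(C)=O)CC[C@]2(C)[C@H]1CC/C(C)=C/C(=O)O | target

**Step count**

Total: 12 steps. Longest linear sequence: 11 steps (step 1 or step 2, then steps 3 to 12).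

**Steps most likely to fail**

Step 8. What may go wrong is hydrogen transfer from Bu3SnH to the acyl or the C10 radical before ring closure, or addition of the stannyl radical to the vinyl ketone, so that the cascade stops at open-chain or monocyclic material. The fallback forms the two rings one after the other; it sets out from 10 and comes back at 12. Reduction of selenoester 10 with Bu3SnH under Pd(PPh3)4 catalysis gives methyl (2E,6E,8R)-8-(3-hydroxy-2-methylpent-4-en-2-yl)-3,7-dimethyl-11-oxoundeca-2,6-dienoate F1. Me2AlCl (CH2Cl2, −78 °C) then promotes a type 2 intramolecular carbonyl-ene reaction (C8 to C9, hydrogen taken from C20) to methyl (2E)-5-[(3R)-6-hydroxy-3-(3-hydroxy-2-methylpent-4-en-2-yl)-2-methylidenecyclohexyl]-3-methylpent-2-enoate F2. Dess–Martin oxidation of both carbinols gives methyl (2E)-3-methyl-5-[(3R)-2-methylidene-3-(2-methyl-3-oxopent-4-en-2-yl)-6-oxocyclohexyl]pent-2-enoate F3. Fe(acac)3 and PhSiH3 (EtOH, 60 °C) transfer a hydrogen atom to the C10=C20 methylene and so generate the same C10 radical, which should close ring A on C1; DBU then gives 12.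

Step 9. What may go wrong is poor discrimination between the C3 and C8 carbonyl groups, with over-reduction at C8. The fallback sets out from 12 and comes back at 15. Excess NaBH4 gives methyl (13E)-3β,8-dihydroxy-17-norlabd-13-en-15-oate F4. Ac2O and pyridine at 0 °C should acetylate only the equatorial 3β-hydroxyl, the C8 hydroxyl being flanked by C9 and the C10 methyl, to give methyl (13E)-3β-acetoxy-8-hydroxy-17-norlabd-13-en-15-oate F5. Dess–Martin oxidation gives methyl (13E)-3β-acetoxy-8-oxo-17-norlabd-13-en-15-oate F6, and Takai–Lombardo methylenation gives methyl (13E)-3β-acetoxylabda-8(17),13-dien-15-oate F7. LiOH then cleaves both the acetate and the methyl ester to 15, which re-enters at step 12.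

Step 3. What may go wrong is incomplete facial control at the aldehyde, which the Claisen step would pass on to C5 as lowered enantiomeric purity. The fallback sets out from 5 and 3 and comes back at 6. Ligand-free CrCl2/NiCl2 coupling gives racemic dimethyl (2E,7Z)-6-hydroxy-3,7-dimethylundeca-2,7-dienedioate F8. Dess–Martin oxidation gives dimethyl (2E,7Z)-3,7-dimethyl-6-oxoundeca-2,7-dienedioate F9. Corey–Bakshi–Shibata reduction with the (S)-methyl oxazaborolidine and BH3·SMe2, the alkenyl group acting as the large substituent, should return the 6R alcohol 6.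

**Further compounds**

F1 | step 8 | methyl (2E,6E,8R)-8-(3-hydroxy-2-methylpent-4-en-2-yl)-3,7-dimethyl-11-oxoundeca-2,6-dienoate | O=CCC[C@H](/C(C)=C/CC/C(C)=C/C(=O)OC)C(C)(C)C(O)C=C
F2 | step 8 | methyl (2E)-5-[(3R)-6-hydroxy-3-(3-hydroxy-2-methylpent-4-en-2-yl)-2-methylidenecyclohexyl]-3-methylpent-2-enoate | OC1CC[C@@H](C(C)(C)C(O)C=C)C(=C)C1CC/C(C)=C/C(=O)OC
F3 | step 8 | methyl (2E)-3-methyl-5-[(3R)-2-methylidene-3-(2-methyl-3-oxopent-4-en-2-yl)-6-oxocyclohexyl]pent-2-enoate | O=C1CC[C@@H](C(C)(C)C(=O)C=C)C(=C)C1CC/C(C)=C/C(=O)OC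
F4 | step 9 | methyl (13E)-3β,8-dihydroxy-17-norlabd-13-en-15-oate | OC1CC[C@H]2C(C)(C)[C@@H](O)CC[C@]2(C)[C@H]1CC/C(C)=C/C(=O)OC
F5 | step 9 | methyl (13E)-3β-acetoxy-8-hydroxy-17-norlabd-13-en-15-oate | OC1CC[C@H]2C(C)(C)[C@@H](OC(C)=O)CC[C@]2(C)[C@H]1CC/C(C)=C/C(=O)OC
F6 | step 9 | methyl (13E)-3β-acetoxy-8-oxo-17-norlabd-13-en-15-oate | O=C1CC[C@H]2C(C)(C)[C@@H](OC(C)=O)CC[C@]2(C)[C@H]1CC/C(C)=C/C(=O)OC
F7 | step 9 | methyl (13E)-3β-acetoxylabda-8(17),13-dien-15-oate | C=C1CC[C@H]2C(C)(C)[C@@H](OC(C)=O)CC[C@]2(C)[C@H]1CC/C(C)=C/C(=O)OC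
F8 | step 3 | racemic dimethyl (2E,7Z)-6-hydroxy-3,7-dimethylundeca-2,7-dienedioate | COC(=O)/C=C(\C)CCC(O)/C(C)=C\CCC(=O)OC
F9 | step 3 | dimethyl (2E,7Z)-3,7-dimethyl-6-oxoundeca-2,7-dienedioate | COC(=O)/C=C(\C)CCC(=O)/C(C)=C\CCC(=O)OC
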